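**Retrosynthetic overview**
1. Last operation: acid-catalysed removal of two MOM ethers from the fully assembled 1,3-diketone.
2. Key disconnection: the CH2–C(=O) bond on the ring B side of the propane-1,3-dione. This gives the enolate of 2-methoxy-4-(methoxymethoxy)-3-prenylacetophenone (ring A fragment) and methyl 4-(methoxymethoxy)benzoate (ring B fragment), joined by a crossed Claisen condensation.
3. Ring A fragment: the prenyl group comes from an allyl group by cross metathesis with 2-methyl-2-butene. The C3-allyl group comes from the aromatic Claisen rearrangement of the 4-O-allyl ether of 2,4-dihydroxyacetophenone. The chelated 2-OH allows 4-O-MOM protection first and 2-O-methylation second.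
4. No ring is formed. Both benzene rings are bought, as 2,4-dihydroxyacetophenone and methyl 4-hydroxybenzoate.

Assumption: the target has no stereocentre and no E/Z-isomeric double bond, so it is achiral and no enantiomer has to be selected. It is drawn as the diketo tautomer, which equilibrates with its enol.

**Route**

Step 1
Reactants: 1 2,4-dihydroxyacetophenone
Product: 2 4-allyloxy-2-hydroxyacetophenone
Conditions: allyl bromide (1.1 equiv), K2CO3 (1.3 equiv), acetone, reflux, 8 h
Reagents that add atoms: allyl bromide C=CCBr
Why: Williamson ether synthesis in which the free, more acidic 4-OH is alkylated, while the 2-OH is held in a hydrogen bond to the acetyl C=O and stays untouched.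

Step 2
Reactants: 2 4-allyloxy-2-hydroxyacetophenone
Product: 4 3-allyl-2,4-dihydroxyacetophenone, via 6-allylcyclohexadienone tautomer 3 (not isolated)
Conditions: N,N-diethylaniline, N2, 205 °C, 5 h; recrystallise
Reagents that add atoms: none
Why: Aromatic Claisen rearrangement ([3,3]-sigmatropic shift, then tautomerisation) in which the 2-OH/acetyl chelate gives the C3–C4 bond more double-bond character, so the allyl group migrates to C3 rather than C5, and the transient sp3 centre of 3 is lost on rearomatisation.

Step 3
Reactants: 4 3-allyl-2,4-dihydroxyacetophenone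
Product: 5 3-allyl-2-hydroxy-4-(methoxymethoxy)acetophenone
Conditions: MOMCl (1.15 equiv), K2CO3 (2 equiv), acetone, 0 °C to rt, 4 h
Reagents that add atoms: chloromethyl methyl ether (MOMCl) COCCl
Why: Chemoselective Williamson-type O-alkylation in which the weak base and the very reactive MOMCl engage only the non-chelated 4-OH, leaving the hydrogen-bonded 2-OH free for the next step.

Step 4
Reactants: 5 3-allyl-2-hydroxy-4-(methoxymethoxy)acetophenone
Product: 6 3-allyl-2-methoxy-4-(methoxymethoxy)acetophenone
Conditions: MeI (2.5 equiv), K2CO3 (2.5 equiv), DMF, rt to 40 °C (closed flask), 14 h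
Reagents that add atoms: iodomethane (MeI) CI
Why: Williamson O-methylation in which polar aprotic DMF and excess base break the chelate so the remaining phenoxide is methylated, while K2CO3 is far too weak to enolise the acetyl group and no C-methylation occurs.

Step 5
Reactants: 6 3-allyl-2-methoxy-4-(methoxymethoxy)acetophenone
Product: 7 2-methoxy-4-(methoxymethoxy)-3-(3-methylbut-2-enyl)acetophenone
Conditions: 2-methyl-2-butene/CH2Cl2 1:1 (large excess of olefin), second-generation Grubbs catalyst (H2IMes)(PCy3)Cl2Ru=CHPh (3 mol %), 40 °C, sealed tube, 12 h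
Reagents that add atoms: 2-methyl-2-butene CC=C(C)C
Why: Olefin cross metathesis in which the terminal allyl olefin exchanges its CH2 terminus for the isopropylidene unit of the excess olefin, a volatile alkene leaves, the trisubstituted product no longer re-enters the cycle, and there is no E/Z issue because the new terminus carries two methyl groups.

Step 6
Reactants: 8 methyl 4-hydroxybenzoate
Product: 9 methyl 4-(methoxymethoxy)benzoate
Conditions: MOMCl (1.2 equiv), K2CO3 (2 equiv), acetone, 0 °C to rt, 5 h
Reagents that add atoms: chloromethyl methyl ether (MOMCl) COCCl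
Why: Williamson-type MOM ether formation masks the acidic phenol, which would otherwise consume base and become a phenoxide that deactivates the ester in the condensation.

Step 7
Reactants: 7 2-methoxy-4-(methoxymethoxy)-3-(3-methylbut-2-enyl)acetophenone; 9 methyl 4-(methoxymethoxy)benzoate (1.5 equiv)
Product: 12 1-[2-methoxy-4-(methoxymethoxy)-3-(3-methylbut-2-enyl)phenyl]-3-[4-(methoxymethoxy)phenyl]propane-1,3-dione, via sodium enolate 10 (not isolated), via sodium diketonate 11 (not isolated)
Conditions: NaH (3 equiv) and 9 in THF at reflux, 7 added over 1 h, reflux 5 h; AcOH quench at 0 °C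
Reagents that add atoms: none
Why: Crossed Claisen condensation in which ester 9 has no α-hydrogen and is kept in excess, so only the enolate of 7 can be the nucleophile, irreversible deprotonation to the chelated diketonate 11 drives the equilibrium, the MOM ethers, methyl ether and prenyl group are inert to NaH, and no stereocentre is created.

Step 8
Reactants: 12 1-[2-methoxy-4-(methoxymethoxy)-3-(3-methylbut-2-enyl)phenyl]-3-[4-(methoxymethoxy)phenyl]propane-1,3-dione
Product: 13 1-[4-hydroxy-2-methoxy-3-(3-methylbut-2-enyl)phenyl]-3-(4-hydroxyphenyl)propane-1,3-dione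
Conditions: HCl (ca. 0.3 M, from conc. aq HCl) in MeOH, 45 °C, 1–2 h, stopped at full conversion (TLC)
Reagents that add atoms: none
Why: Acid-catalysed transacetalisation (MOM cleavage) hands both CH2OMe groups to methanol under conditions too mild to protonate the prenyl double bond (no chroman), and because O2 is methylated the diketone cannot close to a flavone.

**Compound list**
1 | 2,4-dihydroxyacetophenone | CC(=O)c1ccc(O)cc1O | starting material
2 | 4-allyloxy-2-hydroxyacetophenone | CC(=O)c1ccc(OCC=C)cc1O | intermediate
3 | 4-acetyl-5-hydroxy-6-(prop-2-enyl)cyclohexa-2,4-dien-1-one (racemic, transient, not isolated) | CC(=O)C1=C(O)C(CC=C)C(=O)C=C1 | intermediate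
4 | 3-allyl-2,4-dihydroxyacetophenone | CC(=O)c1ccc(O)c(CC=C)c1O | intermediate
5 | 3-allyl-2-hydroxy-4-(methoxymethoxy)acetophenone | CC(=O)c1ccc(OCOC)c(CC=C)c1O | intermediate
6 | 3-allyl-2-methoxy-4-(methoxymethoxy)acetophenone | CC(=O)c1ccc(OCOC)c(CC=C)c1OC | intermediate
7 | 2-methoxy-4-(methoxymethoxy)-3-(3-methylbut-2-enyl)acetophenone | CC(=O)c1ccc(OCOC)c(CC=C(C)C)c1OC | intermediate
8 | methyl 4-hydroxybenzoate | COC(=O)c1ccc(O)cc1 | starting material
9 | methyl 4-(methoxymethoxy)benzoate | COC(=O)c1ccc(OCOC)cc1 | intermediate
10 | sodium enolate of 7 (not isolated) | C=C([O-])c1ccc(OCOC)c(CC=C(C)C)c1OC.[Na+] | intermediate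
11 | sodium salt of diketone 12 (not isolated) | COCOc1ccc(cc1)C(=O)[CH-]C(=O)c1ccc(OCOC)c(CC=C(C)C)c1OC.[Na+] | intermediate
12 | 1-[2-methoxy-4-(methoxymethoxy)-3-(3-methylbut-2-enyl)phenyl]-3-[4-(methoxymethoxy)phenyl]propane-1,3-dione | COCOc1ccc(cc1)C(=O)CC(=O)c1ccc(OCOC)c(CC=C(C)C)c1OC | intermediate
13 | 1-[4-hydroxy-2-methoxy-3-(3-methylbut-2-enyl)phenyl]-3-(4-hydroxyphenyl)propane-1,3-dione (CNP0308388.0, achiral) | COc1c(C(=O)CC(=O)c2ccc(O)cc2)ccc(O)c1CC=C(C)C | target

**Count**
Total steps: 8. Longest linear sequence: 7 (steps 1, 2, 3, 4, 5, 7, 8). Step 6 is the one-step side branch.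

**Three steps most likely to fail**

Step 5. The risks are ruthenium hydride-induced migration of the allyl double bond into conjugation and stalled conversion at the doubly ortho-flanked allyl group. In the fallback the allyl handle is given up and the intact prenyl group is brought in by cross-coupling. It sets out from 1. Iodination with I2/HIO3 in aqueous EtOH at 35 °C gives 2,4-dihydroxy-3-iodoacetophenone F1. Selective protection with MOMCl/K2CO3 in acetone gives 2-hydroxy-3-iodo-4-(methoxymethoxy)acetophenone F2. Methylation with MeI/K2CO3 in DMF gives 3-iodo-2-methoxy-4-(methoxymethoxy)acetophenone F3. Stille coupling of this iodide with tributyl(3-methylbut-2-enyl)stannane (Pd(PPh3)4 5 mol %, DMF, 90 °C) comes back to the route at 7.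

Step 7. The risks are that the electron-rich benzoate is a sluggish electrophile and that the ketone self-condenses. In the fallback the ester is replaced by the far more electrophilic aldehyde, and the oxidation level is corrected afterwards (aldol addition, then oxidation). 4-Hydroxybenzaldehyde with MOMCl/K2CO3 in acetone gives 4-(methoxymethoxy)benzaldehyde F4. The fallback sets out from 7, which LiN(SiMe3)2 (1.1 equiv, THF, −78 °C) converts into its lithium enolate F5. Addition of the aldehyde at −78 °C gives the lithium aldolate F6. An AcOH quench gives racemic 3-hydroxy-1-[2-methoxy-4-(methoxymethoxy)-3-(3-methylbut-2-enyl)phenyl]-3-[4-(methoxymethoxy)phenyl]propan-1-one F7. Oxidation with 2-iodoxybenzoic acid (IBX, EtOAc, 75 °C) erases the carbinol stereocentre and comes back to the route at 12.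

Step 8. The risk is acid-induced cyclisation of the freed 4-OH onto the neighbouring prenyl group to give a 2,2-dimethylchroman. In the fallback the order is changed so that the prenyl group is never exposed to acid: the metathesis becomes the last operation. It sets out from 6. Under the conditions of step 7, 6 passes through its sodium enolate F8 and the sodium diketonate F9, and gives with 9 the compound 1-[3-allyl-2-methoxy-4-(methoxymethoxy)phenyl]-3-[4-(methoxymethoxy)phenyl]propane-1,3-dione F10. HCl in MeOH, to which the simple allyl group is indifferent, gives 1-(3-allyl-4-hydroxy-2-methoxyphenyl)-3-(4-hydroxyphenyl)propane-1,3-dione F11. Cross metathesis of this diphenol with excess 2-methyl-2-butene and the second-generation Grubbs catalyst (H2IMes)(PCy3)Cl2Ru=CHPh (5 mol %, CH2Cl2, 40 °C) comes back to the route at 13.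

**Further compounds**
F1 | step 5 | 2,4-dihydroxy-3-iodoacetophenone | CC(=O)c1ccc(O)c(I)c1O
F2 | step 5 | 2-hydroxy-3-iodo-4-(methoxymethoxy)acetophenone | CC(=O)c1ccc(OCOC)c(I)c1O
F3 | step 5 | 3-iodo-2-methoxy-4-(methoxymethoxy)acetophenone | CC(=O)c1ccc(OCOC)c(I)c1OC
F4 | step 7 | 4-(methoxymethoxy)benzaldehyde | COCOc1ccc(C=O)cc1
F5 | step 7 | lithium enolate of 7 | C=C([O-])c1ccc(OCOC)c(CC=C(C)C)c1OC.[Li+]
F6 | step 7 | lithium aldolate (racemic) | COCOc1ccc(cc1)C([O-])CC(=O)c1ccc(OCOC)c(CC=C(C)C)c1OC.[Li+]
F7 | step 7 | racemic 3-hydroxy-1-[2-methoxy-4-(methoxymethoxy)-3-(3-methylbut-2-enyl)phenyl]-3-[4-(methoxymethoxy)phenyl]propan-1-one | COCOc1ccc(cc1)C(O)CC(=O)c1ccc(OCOC)c(CC=C(C)C)c1OC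
F8 | step 8 | sodium enolate of 6 | C=C([O-])c1ccc(OCOC)c(CC=C)c1OC.[Na+]
F9 | step 8 | sodium salt of diketone F10 | COCOc1ccc(cc1)C(=O)[CH-]C(=O)c1ccc(OCOC)c(CC=C)c1OC.[Na+]
F10 | step 8 | 1-[3-allyl-2-methoxy-4-(methoxymethoxy)phenyl]-3-[4-(methoxymethoxy)phenyl]propane-1,3-dione | COCOc1ccc(cc1)C(=O)CC(=O)c1ccc(OCOC)c(CC=C)c1OC
F11 | step 8 | 1-(3-allyl-4-hydroxy-2-methoxyphenyl)-3-(4-hydroxyphenyl)propane-1,3-dione | COc1c(C(=O)CC(=O)c2ccc(O)cc2)ccc(O)c1CC=C
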